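Numbering used below: chromanone atoms O1, C2, C3, C4, C4a, C5–C8, C8a; hexanoate chain C1' (ester carbon), C2', C3' (the stereocentre on C8), C4'–C6'; the prenyl group sits on C6.

## The problem

- **Ring substitution.** The target is a fully substituted phloroglucinol. Its three ring carbons carry three different carbon groups: the chromanone carbonyl C4 (on C4a), a prenyl group (C6) and the hexanoate chain through C3' (C8). Of its three oxygens, O1 is the pyranone ether and O5–H and O7–H are free.
- **Regiochemistry.** The pyranone must close on the oxygen between the acyl carbon and the chain-bearing carbon, not on the one next to the prenyl carbon. A 5-hydroxychromanone can exchange these two by base-induced ring opening and reclosure (Wessely–Moser-type), which also destroys C2.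
- **Chromanone stereocentres.** C2 and C3 are trans (2S,3S). C3 is enolizable and trans is the thermodynamic arrangement, so C2 controls C3.
- **Remote stereocentre.** C3' (R) is five bonds from C2 across the flat arene. Neither centre can control the other, so two independent catalyst-controlled events are needed.
- **Sensitive groups.** The prenyl group next to free phenols excludes strong acid, hydrogenation and electrophilic halogen once it is present. The ortho-hydroxy ester can relactonize under acid or heat.
- **Enabling feature.** O7–H on C7 is ortho to C8, and C8 carries C3', whose chain ends in C1'. The atoms O7, C7, C8, C3', C2', C1' are therefore a ring-opened six-membered lactone (a 4-propyl-3,4-dihydrocoumarin). O7 is also para to the C4 ketone, so it is the most acidic phenol and its esters are active esters. The O7–C1' bond can thus be made first, as an ordinary ester, and the C8–C3' bond made from it.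

## Retrosynthesis

**13 ⇒ 12.** The methyl ester C1'–OMe bond is exchanged for an O7–C1' bond: 13 is the methanolysis product of lactone 12. This masks the acidic 7-OH and the ester in one ring until the last step. The forward reaction must open an aryl lactone without touching C2; because the leaving O7 is a vinylogous carboxylate, a weak amine base should suffice.

**12 ⇒ 10 (through 11).** The C8–C3' bond is cut while O7–C1' is kept, so 12 becomes its isomer, aryl (E)-hex-2-enoate 10. This is preferred over cutting C3'–C2' (an ortho-quinone methide) or C3'–H (a coumarin reduction) because the stereo-inducing element then sits on the electrophile and the crowded arene only has to act as a nucleophile. 10 has no C3' stereocentre and no lactone ring, and its hexenoyl group has been carried since step 2 as a protecting group. The forward step asks a chiral carbene to ionize the ester to ion pair 11 and to return the acyl group to C8 at its β-carbon, with C8 chosen over C6 and one β-face chosen by the catalyst.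

**10 ⇒ 8 + 9, and 8 ⇒ 7.** The C6–prenyl bond is cut to aryl iodide 8 and stannane 9; the iodide comes from 7 by substitution ortho to the chelated 5-OH. The prenyl group must be in place before the key step, because it is what closes C6 to the migrating acyl group. It must come after ring closure, because the open precursor has two equivalent carbons. The forward steps need C6 over C8 in the iodination and transfer of the prenyl group without allylic transposition.

**7 ⇒ 6 ⇒ 5.** The O1–C2 bond is cut (oxa-Michael) and C3 is set by equilibration. In 5 the two hydroxyls flanking the tigloyl group are equivalent, so closure on either gives the same compound. The O1/O5 question is thereby settled by symmetry before any other ring carbon is substituted. The forward step needs facial control at C2 from a chiral base; C3 then follows thermodynamically.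

**5 ⇒ 3 + 4, and 3 ⇒ 1 + 2.** The ester and the aryl ketone are cut. The para hydroxyl of 3 is the only non-chelated one and is esterified selectively. All carbons of 13 except the ester methyl then come from the four commercial pieces 1, 2, 4 and 9.

## Roads not taken

Alternative 1: The most obvious plan keeps the lactone as a coumarin and cuts no skeletal bond at the stereocentre.
- Cut and key step: Pechmann condensation of 1 with ethyl 3-oxohexanoate gives 5,7-dihydroxy-4-propylcoumarin A1. Tigloylation, ring closure and prenylation lead to the fully substituted coumarin A2. Enantioselective conjugate reduction of its C3=C4 bond (copper hydride from Cu(OAc)2, a silane and a chiral bisphosphine) would give 12.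
- Why the chosen plan is better: acylation of A1 is known to prefer C8, next to the lactone oxygen, whereas the target needs the acyl carbon between the two free hydroxyls and closure onto the hindered peri hydroxyl; two regiochemical decisions are left to substrate bias. The stereo-defining hydride transfer would also come last, on a trisubstituted, doubly ortho-substituted, electron-rich enoate beside an aryl ketone and a prenyl alkene. The chosen plan settles regiochemistry by symmetry and makes C3' by C–C bond formation.

Alternative 2: An ortho-quinone methide at C7/C8, cutting C3'–C2'.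
- Cut and key step: the free 7-phenol A3 (10 without its hexenoyl group), butanal and sodium p-toluenesulfinate give sulfone A4. Base releases the methide A5. A bifunctional squaramide directs the addition of Meldrum's acid, and lactonization with decarboxylation would give 12.
- Why the chosen plan is better: the methide carbon of A5 is flanked by two oxygens (C7=O and C8a–O1), so its butylidene geometry is not biased and a hydrogen-bonding catalyst has little to read. An alkyl-substituted methide can also tautomerize to the alkenylphenol. The sulfone must be made under acid with the prenyl group present, and the sequence is two steps longer and loses acetone and CO2.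

Alternative 3: Early aryl–C3' bond by asymmetric conjugate addition.
- Cut and key step: rhodium-catalysed addition ([RhCl(cod)]2, (S)-BINAP) of 2,4,6-tris(methoxymethoxy)phenylboronic acid A6 to methyl (E)-hex-2-enoate would give ester A7; deprotection, acylation, ring closure and prenylation follow.
- Why the chosen plan is better: 2,6-dioxygenated arylboronic acids protodeboronate easily and transfer slowly. Once the phenols are freed, the hydroxy ester lactonizes and breaks the symmetry, so the O1/O5 closure problem returns. The electron-rich benzylic centre must then survive Friedel–Crafts acid, and at least four protecting-group operations are added.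

Key step: step 7

Assumption: the sense of induction of quinidine in step 3 is taken by analogy with related substrates; should it be opposite, quinine is used and nothing else changes. In step 7, the enantiomer of the triazolium salt that gives 12 is chosen by trial.

Step 1
Reactants: 1 benzene-1,3,5-triol (phloroglucinol); 2 (E)-2-methylbut-2-enoyl chloride (tigloyl chloride)
Product: 3 (E)-2-methyl-1-(2,4,6-trihydroxyphenyl)but-2-en-1-one
Conditions: AlCl3 (3 equiv), PhNO2/CH2Cl2, 0 °C to rt; cold aqueous HCl work-up
Reagents that add atoms: none
Why: Friedel–Crafts C-acylation of a threefold-symmetric, very nucleophilic arene, so only one mono-acyl product is possible; the aluminium chelate of the o-hydroxy ketone resists a second acylation, and the low temperature is meant to keep the enone from cyclizing.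

Step 2
Reactants: 3 (E)-2-methyl-1-(2,4,6-trihydroxyphenyl)but-2-en-1-one; 4 (E)-hex-2-enoic acid
Product: 5 3,5-dihydroxy-4-[(E)-2-methylbut-2-enoyl]phenyl (E)-hex-2-enoate
Conditions: DIC, DMAP (5 mol %), CH2Cl2/THF, 0 °C
Reagents that add atoms: none
Why: Steglich esterification; the para hydroxyl is the only one not hydrogen-bonded to the ketone and is the most acidic, so it should be acylated selectively, which removes the vinylogous acid that would otherwise deactivate the enone in step 3.

Step 3
Reactants: 5 3,5-dihydroxy-4-[(E)-2-methylbut-2-enoyl]phenyl (E)-hex-2-enoate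
Product: 6 (2S,3R)-5-hydroxy-2,3-dimethyl-4-oxo-3,4-dihydro-2H-chromen-7-yl (E)-hex-2-enoate
Conditions: quinidine (C20H24N2O2, 15 mol %), PhCl, 15 °C to rt
Reagents that add atoms: none
Why: cinchona-base-catalysed intramolecular oxa-Michael addition of an o-tigloylphenol (6-endo-trig), in which the quinuclidine nitrogen activates the phenol and the C9 hydroxyl binds the ketone, so the catalyst sets C2 as S; the two flanking hydroxyls are equivalent, so no regiochemical choice arises, and kinetic protonation should give mainly the cis isomer, any trans isomer 7 formed alongside being carried on.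

Step 4
Reactants: 6 (2S,3R)-5-hydroxy-2,3-dimethyl-4-oxo-3,4-dihydro-2H-chromen-7-yl (E)-hex-2-enoate
Product: 7 (2S,3S)-5-hydroxy-2,3-dimethyl-4-oxo-3,4-dihydro-2H-chromen-7-yl (E)-hex-2-enoate
Conditions: MgBr2·OEt2, Et3N, CH2Cl2, rt
Reagents that add atoms: none
Why: soft enolization through the magnesium chelate of O5 and the C4 ketone epimerizes only C3; the trans isomer with both methyl groups pseudo-equatorial is the thermodynamic one, so cis and trans material converge on (2S,3S) while C2 is untouched as long as no β-elimination occurs.

Step 5
Reactants: 7 (2S,3S)-5-hydroxy-2,3-dimethyl-4-oxo-3,4-dihydro-2H-chromen-7-yl (E)-hex-2-enoate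
Product: 8 (2S,3S)-5-hydroxy-6-iodo-2,3-dimethyl-4-oxo-3,4-dihydro-2H-chromen-7-yl (E)-hex-2-enoate
Conditions: NIS (1.05 equiv), CF3CO2H (10 mol %), MeCN, 0 °C, dark
Reagents that add atoms: N-iodosuccinimide, O=C1CCC(=O)N1I
Why: electrophilic aromatic iodination; 5-hydroxy-7-O-substituted chromones and flavones are known to be iodinated ortho to the free chelated 5-OH (C6) rather than at C8, and because the 7-O substituent is ortho to both candidates, changing it from alkyl to acyl should not change that preference; the enoate alkene is electron-poor and inert.

Step 6
Reactants: 8 (2S,3S)-5-hydroxy-6-iodo-2,3-dimethyl-4-oxo-3,4-dihydro-2H-chromen-7-yl (E)-hex-2-enoate; 9 tributyl(3-methylbut-2-en-1-yl)stannane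
Product: 10 (2S,3S)-5-hydroxy-2,3-dimethyl-6-(3-methylbut-2-en-1-yl)-4-oxo-3,4-dihydro-2H-chromen-7-yl (E)-hex-2-enoate
Conditions: Pd2(dba)3 (2.5 mol %), P(2-furyl)3 (10 mol %), 1,4-dioxane, 80 °C
Reagents that add atoms: none
Why: Stille coupling under neutral conditions, which the active ester and the free chelated phenol tolerate; reductive elimination at the less hindered allyl terminus should give the linear prenyl group, and amine-free dioxane avoids aminolysis of the ester.

Step 7
Reactants: 10 (2S,3S)-5-hydroxy-2,3-dimethyl-6-(3-methylbut-2-en-1-yl)-4-oxo-3,4-dihydro-2H-chromen-7-yl (E)-hex-2-enoate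
Product: 12 (3'R)-7-O,1'-lactone of 3-[(2S,3S)-5,7-dihydroxy-2,3-dimethyl-6-(3-methylbut-2-en-1-yl)-4-oxo-3,4-dihydro-2H-chromen-8-yl]hexanoic acid (a 4-propyl-3,4-dihydrocoumarin ring fused at C7–C8), via acyl azolium phenoxide ion pair 11 (not isolated)
Conditions: cis-2-mesityl-5a,10b-dihydro-4H,6H-indeno[2,1-b][1,2,4]triazolo[4,3-d][1,4]oxazin-2-ium chloride (15 mol %; a single enantiomer, whichever gives 3'R), i-Pr2NEt (20 mol %), 4 Å molecular sieves, toluene, rt to 40 °C
Reagents that add atoms: none
Why: Proposed new method: the free carbene adds to the ester carbonyl of 10 and expels the O7 phenoxide (a leaving group comparable to 4-nitrophenoxide because O7 is para to the C4 ketone) to give the α,β-unsaturated acyl azolium/phenoxide ion pair 11; the phenoxide then either re-adds through O7 to the azolium carbonyl and the hemiacetal undergoes a [3,3] (Coates–Claisen) shift, or it attacks directly through C8, in both cases forming the C8–C3' bond at the β-carbon, after which proton transfer restores the arene and O7 acylates the saturated acyl azolium to release the carbene. The closest known reactions are the carbene-catalysed rearrangement of α,β-unsaturated enol esters to dihydropyranones, carbene activation of α,β-unsaturated 4-nitrophenyl esters, and the enantioselective [3+3] annulation of unsaturated acyl azoliums with naphthols to 4-substituted dihydrocoumarins; new here is that one aryl ester supplies both partners. The lactone ring (O7, C7, C8, C3', C2', C1') closes in two events, C8–C3' bond formation by the formal [3,3] shift or conjugate addition and then a 6-exo-trig O-acylation. The only new stereocentre, C3', is set by the catalyst alone: the indane wall of the appropriate triazolium enantiomer shields one face of the acyl azolium so that C8 adds to the Re face of the β-carbon, which gives R, and the chromanone centres are too remote to interfere. The step needs C8 over C6 and C over O: C6 is blocked by the prenyl group (attack there could not rearomatize and should revert), O-reacylation only regenerates 10, and the chelated 5-OH has no free ortho or para carbon.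

Step 8
Reactants: 12 (3'R)-7-O,1'-lactone of 3-[(2S,3S)-5,7-dihydroxy-2,3-dimethyl-6-(3-methylbut-2-en-1-yl)-4-oxo-3,4-dihydro-2H-chromen-8-yl]hexanoic acid
Product: 13 methyl (3R)-3-[(2S,3S)-5,7-dihydroxy-2,3-dimethyl-6-(3-methylbut-2-en-1-yl)-4-oxo-3,4-dihydro-2H-chromen-8-yl]hexanoate
Conditions: MeOH, Et3N (2 equiv), DMAP (5 mol %), 0 °C to rt; AcOH quench, concentration without heating
Reagents that add atoms: methanol, CO
Why: transesterification of an activated aryl lactone; the released O7 is a vinylogous carboxylate, so the equilibrium should lie on the open side in methanol and a weak amine base suffices, which leaves C2 (no ring opening), C3 (already thermodynamic) and C3' (not acidic) unchanged, and the prenyl group meets no acid.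

Compound list

1 | benzene-1,3,5-triol (phloroglucinol) | Oc1cc(O)cc(O)c1 | starting material
2 | (E)-2-methylbut-2-enoyl chloride | C/C=C(\C)C(Cl)=O | starting material
3 | (E)-2-methyl-1-(2,4,6-trihydroxyphenyl)but-2-en-1-one | C/C=C(\C)C(=O)c1c(O)cc(O)cc1O | intermediate
4 | (E)-hex-2-enoic acid | CCC/C=C/C(=O)O | starting material
5 | 3,5-dihydroxy-4-[(E)-2-methylbut-2-enoyl]phenyl (E)-hex-2-enoate | CCC/C=C/C(=O)Oc1cc(O)c(C(=O)/C(C)=C/C)c(O)c1 | intermediate
6 | (2S,3R)-5-hydroxy-2,3-dimethyl-4-oxo-3,4-dihydro-2H-chromen-7-yl (E)-hex-2-enoate | CCC/C=C/C(=O)Oc1cc(O)c2C(=O)[C@H](C)[C@H](C)Oc2c1 | intermediate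
7 | (2S,3S)-5-hydroxy-2,3-dimethyl-4-oxo-3,4-dihydro-2H-chromen-7-yl (E)-hex-2-enoate | CCC/C=C/C(=O)Oc1cc(O)c2C(=O)[C@@H](C)[C@H](C)Oc2c1 | intermediate
8 | (2S,3S)-5-hydroxy-6-iodo-2,3-dimethyl-4-oxo-3,4-dihydro-2H-chromen-7-yl (E)-hex-2-enoate | CCC/C=C/C(=O)Oc1c(I)c(O)c2C(=O)[C@@H](C)[C@H](C)Oc2c1 | intermediate
9 | tributyl(3-methylbut-2-en-1-yl)stannane | CCCC[Sn](CCCC)(CCCC)CC=C(C)C | starting material
10 | (2S,3S)-5-hydroxy-2,3-dimethyl-6-(3-methylbut-2-en-1-yl)-4-oxo-3,4-dihydro-2H-chromen-7-yl (E)-hex-2-enoate | CCC/C=C/C(=O)Oc1c(CC=C(C)C)c(O)c2C(=O)[C@@H](C)[C@H](C)Oc2c1 | intermediate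
11 | ion pair of the cis-1-[(E)-hex-2-enoyl]-2-mesityl-5a,10b-dihydro-4H,6H-indeno[2,1-b][1,2,4]triazolo[4,3-d][1,4]oxazin-2-ium cation and the 7-phenoxide of (2S,3S)-5,7-dihydroxy-2,3-dimethyl-6-(3-methylbut-2-en-1-yl)-2,3-dihydro-4H-chromen-4-one (triazolium stereocentres left unspecified in the SMILES) | CCC/C=C/C(=O)c1[n+](-c2c(C)cc(C)cc2C)nc2COC3Cc4ccccc4C3n12.[O-]c1c(CC=C(C)C)c(O)c2C(=O)[C@@H](C)[C@H](C)Oc2c1 | intermediate
12 | (3'R)-7-O,1'-lactone of 3-[(2S,3S)-5,7-dihydroxy-2,3-dimethyl-6-(3-methylbut-2-en-1-yl)-4-oxo-3,4-dihydro-2H-chromen-8-yl]hexanoic acid | CCC[C@@H]1CC(=O)Oc2c(CC=C(C)C)c(O)c3C(=O)[C@@H](C)[C@H](C)Oc3c12 | intermediate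
13 | methyl (3R)-3-[(2S,3S)-5,7-dihydroxy-2,3-dimethyl-6-(3-methylbut-2-en-1-yl)-4-oxo-3,4-dihydro-2H-chromen-8-yl]hexanoate | CCC[C@H](CC(=O)OC)c1c(O)c(CC=C(C)C)c(O)c2c1O[C@@H](C)[C@H](C)C2=O | target

Total step count: 8. Longest linear sequence: 8 steps, from 1.

Least certain steps

Step 7 (key step, proposed new method).
- What may go wrong: the ion pair may collapse only by O-reacylation, a degenerate return to 10. The phenoxide may drift out of the chiral ion pair before C–C bond formation, eroding facial selectivity. The carbene may add in conjugate fashion to the enoate, or the acyl azolium may be deprotonated at its γ-carbon.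
- Fallback (known chemistry): it sets out from 10. The 7-O-ester is cleaved with MeOH/Et3N at rt to the free phenol (2S,3S)-5,7-dihydroxy-2,3-dimethyl-6-(3-methylbut-2-en-1-yl)-2,3-dihydro-4H-chromen-4-one F1. F1 is then joined with commercial (E)-hex-2-enal in the established oxidative carbene-catalysed [3+3] annulation of enals with naphthols and related enol-type carbon nucleophiles ((5aS,10bR)-2-mesityl-5a,10b-dihydro-4H,6H-indeno[2,1-b][1,2,4]triazolo[4,3-d][1,4]oxazin-2-ium chloride, i-Pr2NEt, 3,3',5,5'-tetra-tert-butyl-4,4'-diphenoquinone as oxidant, toluene, rt). Here the acyl azolium comes from the aldehyde and no ester has to be ionized. The sense of induction in this annulation is taken by analogy with related substrates; should it be opposite, the (5aR,10bS) salt is used and nothing else changes. The product is 12, where the route is rejoined.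

Step 3.
- What may go wrong: racemic background closure by adventitious base; weak facial discrimination because the second ortho hydroxyl competes for the catalyst's hydrogen bonds; acyl transfer from the active 7-O-ester to the hydroxyl of the alkaloid, which would use up the catalyst.
- Fallback: it sets out from 5. An achiral base (Et3N, MeCN, rt) closes the ring and equilibrates C3, giving 7 together with its enantiomer (2R,3R)-5-hydroxy-2,3-dimethyl-4-oxo-3,4-dihydro-2H-chromen-7-yl (E)-hex-2-enoate F2. The two are separated by chromatography on a chiral stationary phase. F2 is returned to the racemate with DBU through ring opening and reclosure and separated again. The route is rejoined at 7.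

Step 5.
- What may go wrong: substitution para to the 5-OH (at C8) instead of ortho, or double iodination, because both open carbons are activated by three oxygens; the extrapolation from 7-alkoxy to 7-acyloxy substrates is untested.
- Fallback: it sets out from 7 and replaces electrophilic substitution by an intramolecular oxygen-to-carbon transfer. Pd(PPh3)4-catalysed O-alkylation of the 5-OH with tert-butyl (2-methylbut-3-en-2-yl) carbonate (THF, rt) gives the tertiary allyl ether (2S,3S)-2,3-dimethyl-5-[(2-methylbut-3-en-2-yl)oxy]-4-oxo-3,4-dihydro-2H-chromen-7-yl (E)-hex-2-enoate F3. Heating (toluene, 100–110 °C) brings about the aromatic Claisen rearrangement to C6, the only free ortho position of O5, with allylic inversion to the linear prenyl group. This gives 10 directly, so steps 5 and 6 are both replaced, and the route is rejoined at 10.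

Step 6.
- What may go wrong: slow transmetalation at the doubly ortho-substituted arylpalladium intermediate, which leaves time for intramolecular carbopalladation of the neighbouring enoate or for protodeiodination; partial allylic transposition to the 1,1-dimethylallyl isomer.
- Fallback: it sets out from 8 and inverts the order. The iodide, which blocks C6 as the prenyl group does, is first carried through the oxygen-to-carbon acyl transfer of step 7. This gives the iodo-lactone (3'R)-7-O,1'-lactone of 3-[(2S,3S)-5,7-dihydroxy-6-iodo-2,3-dimethyl-4-oxo-3,4-dihydro-2H-chromen-8-yl]hexanoic acid F4, which has no alkene left. Stille coupling of F4 with 9 under the conditions of step 6 then gives 12, where the route is rejoined.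

Further compounds

F1 | step 7 | (2S,3S)-5,7-dihydroxy-2,3-dimethyl-6-(3-methylbut-2-en-1-yl)-2,3-dihydro-4H-chromen-4-one | Oc1c(CC=C(C)C)c(O)c2C(=O)[C@@H](C)[C@H](C)Oc2c1
F2 | step 3 | (2R,3R)-5-hydroxy-2,3-dimethyl-4-oxo-3,4-dihydro-2H-chromen-7-yl (E)-hex-2-enoate | CCC/C=C/C(=O)Oc1cc(O)c2C(=O)[C@H](C)[C@@H](C)Oc2c1
F3 | step 5 | (2S,3S)-2,3-dimethyl-5-[(2-methylbut-3-en-2-yl)oxy]-4-oxo-3,4-dihydro-2H-chromen-7-yl (E)-hex-2-enoate | CCC/C=C/C(=O)Oc1cc(OC(C)(C)C=C)c2C(=O)[C@@H](C)[C@H](C)Oc2c1
F4 | step 6 | (3'R)-7-O,1'-lactone of 3-[(2S,3S)-5,7-dihydroxy-6-iodo-2,3-dimethyl-4-oxo-3,4-dihydro-2H-chromen-8-yl]hexanoic acid | CCC[C@@H]1CC(=O)Oc2c(I)c(O)c3C(=O)[C@@H](C)[C@H](C)Oc3c12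
A1 | alternative 1 | 5,7-dihydroxy-4-propyl-2H-chromen-2-one | CCCc1cc(=O)oc2cc(O)cc(O)c12
A2 | alternative 1 | 3',2'-didehydro analogue of 12 (the 4-propylcoumarin fused at C7–C8 of the (2S,3S)-5-hydroxy-2,3-dimethyl-6-prenylchroman-4-one) | CCCC1=CC(=O)Oc2c(CC=C(C)C)c(O)c3C(=O)[C@@H](C)[C@H](C)Oc3c12
A3 | alternative 2 | (2S,3S)-5,7-dihydroxy-2,3-dimethyl-6-(3-methylbut-2-en-1-yl)-2,3-dihydro-4H-chromen-4-one | Oc1c(CC=C(C)C)c(O)c2C(=O)[C@@H](C)[C@H](C)Oc2c1
A4 | alternative 2 | (2S,3S)-5,7-dihydroxy-2,3-dimethyl-6-(3-methylbut-2-en-1-yl)-8-[1-(4-methylbenzenesulfonyl)butyl]-2,3-dihydro-4H-chromen-4-one (both epimers at the sulfone carbon) | CCCC(c1c(O)c(CC=C(C)C)c(O)c2C(=O)[C@@H](C)[C@H](C)Oc12)S(=O)(=O)c1ccc(C)cc1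
A5 | alternative 2 | (2S,3S)-8-butylidene-5-hydroxy-2,3-dimethyl-6-(3-methylbut-2-en-1-yl)-2,3-dihydro-4H-chromene-4,7(8H)-dione (ortho-quinone methide, alkene geometry undefined) | CCCC=C1C(=O)C(CC=C(C)C)=C(O)C2=C1O[C@@H](C)[C@H](C)C2=O
A6 | alternative 3 | 2,4,6-tris(methoxymethoxy)phenylboronic acid | COCOc1cc(OCOC)c(B(O)O)c(OCOC)c1
A7 | alternative 3 | methyl (3R)-3-[2,4,6-tris(methoxymethoxy)phenyl]hexanoate | CCC[C@H](CC(=O)OC)c1c(OCOC)cc(OCOC)cc1OCOC
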